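**Retrosynthetic overview**
1. Feature: ring C is a benzene ring with oxygens on C-1 and C-3, the diarylmethine carbon on C-2 between them, and the (E)-styryl arm (ring D) on C-5. Read round the ring, this is the chain CH3-CO-CH(R)-CO-CH2-CO-CH=CH-Ar folded so that the methyl carbon meets the cinnamoyl carbonyl.
2. Late disconnections: removing the two isopropyl ethers (rings B and D) and the two ring-C methyl ethers leads back to a free 2-alkyl-5-styrylresorcinol.
3. Key disconnection: the ring-C bond between one ring CH and the styryl-bearing carbon is cut (retro-aldol) to the 1,3,5-triketone. This is handled as its anhydro form, a 2-methyl-3-alkyl-6-styryl-4-pyranone.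
4. The triketone comes from the 1,3-dianion of a 3-substituted pentane-2,4-dione and a cinnamoyl N-methoxy-N-methylamide. The diketone comes from acetylacetone and 4-methoxycinnamaldehyde (iminium-catalysed Michael addition, sole stereocentre), a ring-B aryl Grignard reagent, and ionic deoxygenation.
5. Ring order: rings A, B and D are bought; the pyranone ring is closed first and is then exchanged for carbocyclic ring C.

Key step: step 8

Assumption: the Michael adduct of step 2 is drawn as the open keto-aldehyde although it should equilibrate with its cyclic lactol, and the sense of induction is taken from the usual steric-shielding model of diarylprolinol silyl ether iminium ions (the antipodal catalyst is equally available).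

**Step 1**
Reactants: 1 4-bromo-3-methoxyphenol
Product: 2 1-bromo-2-methoxy-4-(propan-2-yloxy)benzene
Conditions: 2-bromopropane, K2CO3, DMF, 60 °C
Reagents that add atoms: 2-bromopropane, CC(C)Br
Why: Williamson ether synthesis on the phenoxide, the isopropyl ether being chosen because it should survive Grignard formation, trifluoroacetic acid, LDA and hot hydroxide and still fall to BCl3 beside methyl ethers.

**Step 2**
Reactants: 3 pentane-2,4-dione (acetylacetone); 4 (E)-3-(4-methoxyphenyl)prop-2-enal
Product: 5 (3R)-4-acetyl-3-(4-methoxyphenyl)-5-oxohexanal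
Conditions: (S)-α,α-diphenylprolinol trimethylsilyl ether (15 mol %), PhCO2H (15 mol %), CH2Cl2, 0 °C; short silica plug, used at once
Reagents that add atoms: none
Why: Iminium-catalysed asymmetric Michael addition in which the enal forms the (E)-s-trans iminium ion, the face syn to the CPh2(OSiMe3) group is blocked, and the enol of 3 should add to the open face of the β-carbon to set the (R)-centre, the same spatial arrangement that is named S in the target once ring C outranks ring A.

**Step 3**
Reactants: 2 1-bromo-2-methoxy-4-(propan-2-yloxy)benzene; 5 (3R)-4-acetyl-3-(4-methoxyphenyl)-5-oxohexanal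
Product: 7 3-{(1R)-3-hydroxy-3-[2-methoxy-4-(propan-2-yloxy)phenyl]-1-(4-methoxyphenyl)propyl}pentane-2,4-dione (both carbinol epimers), via arylmagnesium bromide 6 (not isolated)
Conditions: 2, Mg, THF, 45 °C (2.5 equiv of 6); then 5, THF, −40 → 0 °C; sat. aq NH4Cl
Reagents that add atoms: none
Why: Grignard 1,2-addition in which the first equivalent of 6 deprotonates the diketone (opening any lactol) to a magnesium diketonate that shields both ketones and cannot undergo retro-Michael cleavage, further 6 adds to the aldehyde, and the uncontrolled carbinol centre is erased in step 4.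

**Step 4**
Reactants: 7 3-{(1R)-3-hydroxy-3-[2-methoxy-4-(propan-2-yloxy)phenyl]-1-(4-methoxyphenyl)propyl}pentane-2,4-dione
Product: 8 3-{(1R)-3-[2-methoxy-4-(propan-2-yloxy)phenyl]-1-(4-methoxyphenyl)propyl}pentane-2,4-dione
Conditions: Et3SiH (4 equiv), TFA (10 equiv), CH2Cl2, −20 → 0 °C
Reagents that add atoms: none
Why: Ionic hydrogenation (Kursanov–Parnes type) in which acid ionises the carbinol to a 2,4-dialkoxybenzyl cation that takes hydride from the silane, capture of the cation by the diketone enol oxygen being reversible under the same acid, while the unactivated ketones and the remote stereocentre should stay untouched.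

**Step 5**
Reactants: 9 4-(propan-2-yloxy)benzaldehyde; 10 diethyl {2-[methoxy(methyl)amino]-2-oxoethyl}phosphonate
Product: 11 (E)-N-methoxy-N-methyl-3-[4-(propan-2-yloxy)phenyl]prop-2-enamide
Conditions: LiCl, DBU, MeCN, rt
Reagents that add atoms: none
Why: Horner–Wadsworth–Emmons olefination under LiCl/amine conditions, which with a stabilised phosphonoacetamide and an aromatic aldehyde should give the (E)-alkene.

**Step 6**
Reactants: 8 3-{(1R)-3-[2-methoxy-4-(propan-2-yloxy)phenyl]-1-(4-methoxyphenyl)propyl}pentane-2,4-dione; 11 (E)-N-methoxy-N-methyl-3-[4-(propan-2-yloxy)phenyl]prop-2-enamide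
Product: 13 (7E)-3-{(1R)-3-[2-methoxy-4-(propan-2-yloxy)phenyl]-1-(4-methoxyphenyl)propyl}-8-[4-(propan-2-yloxy)phenyl]oct-7-ene-2,4,6-trione (keto-enol tautomers; C-3 unassigned), via dilithium dianion 12 (not isolated)
Conditions: LDA (2.2 equiv), THF, −78 → 0 °C; 11 (1.1 equiv), −78 → −20 °C; AcOH, −78 °C
Reagents that add atoms: none
Why: C-acylation of a β-diketone 1,3-dianion, in which the more basic terminal methyl carbanion reacts first and the N-methoxy-N-methylamide favours 1,2- over 1,4-attack and holds the adduct as a chelate until the quench, so that the acidic product cannot protonate unreacted 12.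

**Step 7**
Reactants: 13 (7E)-3-{(1R)-3-[2-methoxy-4-(propan-2-yloxy)phenyl]-1-(4-methoxyphenyl)propyl}-8-[4-(propan-2-yloxy)phenyl]oct-7-ene-2,4,6-trione
Product: 14 2-methyl-3-{(1S)-3-[2-methoxy-4-(propan-2-yloxy)phenyl]-1-(4-methoxyphenyl)propyl}-6-{(E)-2-[4-(propan-2-yloxy)phenyl]ethenyl}-4H-pyran-4-one
Conditions: TFA–CH2Cl2 (1:4), 0 °C → rt
Reagents that add atoms: none
Why: Acid-catalysed cyclodehydration of a 1,3,5-triketone (the enol oxygen of one outer carbonyl adds to the other, then water is lost) is the standard entry to 2,6-disubstituted 4-pyranones, and it turns a labile tautomer mixture into one neutral, purifiable compound in which the chain can be stored and its enantiopurity checked.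

**Step 8**
Reactants: 14 2-methyl-3-{(1S)-3-[2-methoxy-4-(propan-2-yloxy)phenyl]-1-(4-methoxyphenyl)propyl}-6-{(E)-2-[4-(propan-2-yloxy)phenyl]ethenyl}-4H-pyran-4-one
Product: 16 2-{(1S)-3-[2-methoxy-4-(propan-2-yloxy)phenyl]-1-(4-methoxyphenyl)propyl}-5-{(E)-2-[4-(propan-2-yloxy)phenyl]ethenyl}benzene-1,3-diol, via triketone 13 (not isolated), via cyclic ketol 15 (not isolated)
Conditions: KOH (2 M aq, 10 equiv), 1,4-dioxane, degassed, Ar, dark, 70 °C; then 1 M HCl, 0 °C
Reagents that add atoms: water, delivered as hydroxide, O (one H2O is added to 14 to give 13; one H2O is lost again from 15)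
Why: Hydroxide adds to C-6 or C-2 of the pyranone (both sites lead to the same chain), the ring opens by expulsion of the enolate oxygen and 13 is set free as its enolate; the C-1 methyl group, the only enolisable chain end, then attacks the cinnamoyl carbonyl C-6 to give ketol 15, which loses water by E1cB and tautomerises to 16. The closest known reaction type is the base-induced conversion of 2,6-disubstituted 4-pyranones through 1,3,5-triketones into resorcinols (2,6-dimethyl-4-pyranone to orcinol), the flask counterpart of the stilbene-synthase fold. Ring C closes by a 6-(enolendo)-exo-trig aldol addition that makes the bond between the former methyl carbon (a ring CH of 16) and the styryl-bearing carbon. No stereocentre is created in 16, since those of 15 vanish on aromatisation, and the existing methine carbon sits on the α-carbon C-3, is not itself acidified by a carbonyl group and has no leaving group β to an enolate, so it should pass through unchanged. The step needs the aldol to win over reclosure to the pyranone, oxygen addition at the styryl β-carbon and retro-Claisen loss of acetate: the first two are reversible in base, the third is slowed because the chain is held as an enolate from which C-C cleavage would have to expel a dianion, and only the aldol path ends in an irreversible aromatisation. Regiochemistry is fixed by the chain, because C-7 bears no acidic hydrogen and every other aldol pairing would close a four-membered ring, so the alkyl group must end between the two hydroxyls and para to the styryl arm.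

**Step 9**
Reactants: 16 2-{(1S)-3-[2-methoxy-4-(propan-2-yloxy)phenyl]-1-(4-methoxyphenyl)propyl}-5-{(E)-2-[4-(propan-2-yloxy)phenyl]ethenyl}benzene-1,3-diol
Product: 17 1,3-dimethoxy-2-{(1S)-3-[2-methoxy-4-(propan-2-yloxy)phenyl]-1-(4-methoxyphenyl)propyl}-5-{(E)-2-[4-(propan-2-yloxy)phenyl]ethenyl}benzene
Conditions: MeI (6 equiv), K2CO3, DMF, 40 °C, dark
Reagents that add atoms: iodomethane, CI
Why: Double Williamson O-methylation of the resorcinol, in which a polar aprotic solvent and excess iodomethane should overcome the hindrance by the flanking secondary alkyl group and favour O- over C-alkylation.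

**Step 10**
Reactants: 17 1,3-dimethoxy-2-{(1S)-3-[2-methoxy-4-(propan-2-yloxy)phenyl]-1-(4-methoxyphenyl)propyl}-5-{(E)-2-[4-(propan-2-yloxy)phenyl]ethenyl}benzene
Product: 18 4-[(E)-2-(4-{(1S)-3-(4-hydroxy-2-methoxyphenyl)-1-(4-methoxyphenyl)propyl}-3,5-dimethoxyphenyl)ethenyl]phenol (CNP0182684.1)
Conditions: BCl3 (1 M in CH2Cl2, 5 equiv), CH2Cl2, −78 → −10 °C, dark; then ice-water
Reagents that add atoms: none
Why: Lewis-acid ether cleavage in which BCl3 removes the secondary isopropyl groups as 2-chloropropane at temperatures at which unhindered aryl methyl ethers, the stilbene double bond and the diarylmethine centre should persist.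

**Compound list**
1 | 4-bromo-3-methoxyphenol | COc1cc(O)ccc1Br | starting material
2 | 1-bromo-2-methoxy-4-(propan-2-yloxy)benzene | COc1cc(OC(C)C)ccc1Br | intermediate
3 | pentane-2,4-dione (acetylacetone) | CC(=O)CC(C)=O | starting material
4 | (E)-3-(4-methoxyphenyl)prop-2-enal | COc1ccc(/C=C/C=O)cc1 | starting material
5 | (3R)-4-acetyl-3-(4-methoxyphenyl)-5-oxohexanal | CC(=O)C(C(C)=O)[C@@H](CC=O)c1ccc(OC)cc1 | intermediate
6 | [2-methoxy-4-(propan-2-yloxy)phenyl]magnesium bromide | COc1cc(OC(C)C)ccc1[Mg]Br | intermediate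
7 | 3-{(1R)-3-hydroxy-3-[2-methoxy-4-(propan-2-yloxy)phenyl]-1-(4-methoxyphenyl)propyl}pentane-2,4-dione, both carbinol epimers | CC(=O)C(C(C)=O)[C@@H](CC(O)c1ccc(OC(C)C)cc1OC)c1ccc(OC)cc1 | intermediate
8 | 3-{(1R)-3-[2-methoxy-4-(propan-2-yloxy)phenyl]-1-(4-methoxyphenyl)propyl}pentane-2,4-dione | CC(=O)C(C(C)=O)[C@@H](CCc1ccc(OC(C)C)cc1OC)c1ccc(OC)cc1 | intermediate
9 | 4-(propan-2-yloxy)benzaldehyde | CC(C)Oc1ccc(C=O)cc1 | starting material
10 | diethyl {2-[methoxy(methyl)amino]-2-oxoethyl}phosphonate | CCOP(=O)(CC(=O)N(C)OC)OCC | starting material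
11 | (E)-N-methoxy-N-methyl-3-[4-(propan-2-yloxy)phenyl]prop-2-enamide | CON(C)C(=O)/C=C/c1ccc(OC(C)C)cc1 | intermediate
12 | dilithium 1,3-dianion of 8 (bis-enolate, deprotonated at C-3 and at one methyl group) | [Li+].[Li+].C=C([O-])C(=C(C)[O-])[C@@H](CCc1ccc(OC(C)C)cc1OC)c1ccc(OC)cc1 | intermediate
13 | (7E)-3-{(1R)-3-[2-methoxy-4-(propan-2-yloxy)phenyl]-1-(4-methoxyphenyl)propyl}-8-[4-(propan-2-yloxy)phenyl]oct-7-ene-2,4,6-trione | CC(=O)C(C(=O)CC(=O)/C=C/c1ccc(OC(C)C)cc1)[C@@H](CCc1ccc(OC(C)C)cc1OC)c1ccc(OC)cc1 | intermediate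
14 | 2-methyl-3-{(1S)-3-[2-methoxy-4-(propan-2-yloxy)phenyl]-1-(4-methoxyphenyl)propyl}-6-{(E)-2-[4-(propan-2-yloxy)phenyl]ethenyl}-4H-pyran-4-one | Cc1oc(/C=C/c2ccc(OC(C)C)cc2)cc(=O)c1[C@@H](CCc1ccc(OC(C)C)cc1OC)c1ccc(OC)cc1 | intermediate
15 | 5-hydroxy-2-{(1R)-3-[2-methoxy-4-(propan-2-yloxy)phenyl]-1-(4-methoxyphenyl)propyl}-5-{(E)-2-[4-(propan-2-yloxy)phenyl]ethenyl}cyclohexane-1,3-dione | O=C1CC(O)(/C=C/c2ccc(OC(C)C)cc2)CC(=O)C1[C@@H](CCc1ccc(OC(C)C)cc1OC)c1ccc(OC)cc1 | intermediate
16 | 2-{(1S)-3-[2-methoxy-4-(propan-2-yloxy)phenyl]-1-(4-methoxyphenyl)propyl}-5-{(E)-2-[4-(propan-2-yloxy)phenyl]ethenyl}benzene-1,3-diol | Oc1cc(/C=C/c2ccc(OC(C)C)cc2)cc(O)c1[C@@H](CCc1ccc(OC(C)C)cc1OC)c1ccc(OC)cc1 | intermediate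
17 | 1,3-dimethoxy-2-{(1S)-3-[2-methoxy-4-(propan-2-yloxy)phenyl]-1-(4-methoxyphenyl)propyl}-5-{(E)-2-[4-(propan-2-yloxy)phenyl]ethenyl}benzene | COc1cc(/C=C/c2ccc(OC(C)C)cc2)cc(OC)c1[C@@H](CCc1ccc(OC(C)C)cc1OC)c1ccc(OC)cc1 | intermediate
18 | 4-[(E)-2-(4-{(1S)-3-(4-hydroxy-2-methoxyphenyl)-1-(4-methoxyphenyl)propyl}-3,5-dimethoxyphenyl)ethenyl]phenol | COc1ccc([C@H](CCc2ccc(O)cc2OC)c2c(OC)cc(/C=C/c3ccc(O)cc3)cc2OC)cc1 | target

**Step count**
Total steps: 10.
Longest linear sequence: 8 steps (2, 3, 4, 6, 7, 8, 9, 10 from 3 and 4). The sequence from 1 through steps 1, 3, 4, 6–10 has the same length.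

**Steps most likely to fail**

**Step 8.**
- Risk: the acceptor carbonyl is conjugated and tied up in an enolate, so the aldol closure may be outrun by cleavage of the opened chain. The cleavage paths are retro-Claisen loss of the acetyl end and hydration followed by retro-aldol at the styryl double bond. The chain may also simply re-close to the pyranone on acidification.
- Fallback: it sets out from 8 and comes back at 17. It makes ring C with a far more electrophilic acceptor and without the base-sensitive styryl unit, which is added afterwards by olefination.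
- Dianion 12 (from 8 and LDA as in step 6) would be acylated with dimethyl oxalate by inverse addition to give methyl 5-{(1R)-diarylpropyl}-2,4,6-trioxoheptanoate F1.
- Mg(OMe)2 in MeOH should close the methyl carbon onto the α-keto-ester carbonyl and aromatise to methyl 4-{(1S)-diarylpropyl}-3,5-dihydroxybenzoate F2.
- MeI/K2CO3 would give the dimethoxybenzoate F3, and LiAlH4 the benzylic alcohol F4.
- ZnI2/P(OEt)3 in hot toluene would give the diethyl benzylphosphonate F5.
- Horner–Wadsworth–Emmons olefination of F5 with aldehyde 9 (KOtBu, THF) should then deliver the (E)-stilbene 17.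

**Step 2.**
- Risk: addition to the electron-rich iminium ion may be slow. Retro-Michael reversal may erode enantiopurity. Knoevenagel-type 1,2-condensation may compete. The amine may also carry the adduct on into an intramolecular aldol condensation.
- Fallback: it sets out from 2 and comes back at 8, and it also replaces steps 3 and 4. The stereocentre is set by rhodium-catalysed conjugate arylation, and the diketone is masked as a 3,5-dimethylisoxazole, so that no acidic or reversible Michael adduct is involved.
- Grignard reagent 6 from 2 and N-methoxy-N-methylacetamide would give 1-[2-methoxy-4-(propan-2-yloxy)phenyl]ethanone F6.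
- Claisen–Schmidt condensation with commercial 3,5-dimethylisoxazole-4-carbaldehyde (NaOH, EtOH) would give the (E)-isoxazolyl enone F7.
- Hayashi–Miyaura addition of 4-methoxyphenylboronic acid should give the (S)-β,β-diaryl ketone F8. The conditions would be [RhCl(C2H4)2]2, a chiral bicyclooctadiene ligand whose antipode is chosen for the S product, aq KOH and dioxane.
- Et3SiH/TFA would reduce the electron-rich aryl ketone to methylene, giving the (S)-4-alkylisoxazole F9.
- Mo(CO)6 in wet MeCN would cleave the N-O bond to the (Z)-enaminoketone F10, which dilute HCl in THF should hydrolyse to 8.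

**Step 6.**
- Risk: conjugate addition of the dianion to the cinnamoyl acceptor may compete with acylation. The tetrahedral adduct may also collapse early, and the acidic triketone set free would then quench unreacted dianion.
- Fallback: it sets out from 8 and 11 and comes back at 13. It replaces acylation by aldol addition and oxidation.
- i-Bu2AlH (THF, −78 °C) would reduce 11 to (E)-3-[4-(propan-2-yloxy)phenyl]prop-2-enal F11.
- Dianion 12 should add 1,2 to this more reactive, non-enolisable aldehyde at −78 °C to give the 6-hydroxy-2,4-dione F12, whose alkoxide cannot protonate 12.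
- MnO2 in CH2Cl2 should then oxidise the cinnamyl-type allylic alcohol selectively to triketone 13.

**Further compounds**
F1 | step 8 | methyl 5-{(1R)-3-[2-methoxy-4-(propan-2-yloxy)phenyl]-1-(4-methoxyphenyl)propyl}-2,4,6-trioxoheptanoate | COC(=O)C(=O)CC(=O)C(C(C)=O)[C@@H](CCc1ccc(OC(C)C)cc1OC)c1ccc(OC)cc1
F2 | step 8 | methyl 3,5-dihydroxy-4-{(1S)-3-[2-methoxy-4-(propan-2-yloxy)phenyl]-1-(4-methoxyphenyl)propyl}benzoate | COC(=O)c1cc(O)c([C@@H](CCc2ccc(OC(C)C)cc2OC)c2ccc(OC)cc2)c(O)c1
F3 | step 8 | methyl 3,5-dimethoxy-4-{(1S)-3-[2-methoxy-4-(propan-2-yloxy)phenyl]-1-(4-methoxyphenyl)propyl}benzoate | COC(=O)c1cc(OC)c([C@@H](CCc2ccc(OC(C)C)cc2OC)c2ccc(OC)cc2)c(OC)c1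
F4 | step 8 | (3,5-dimethoxy-4-{(1S)-3-[2-methoxy-4-(propan-2-yloxy)phenyl]-1-(4-methoxyphenyl)propyl}phenyl)methanol | OCc1cc(OC)c([C@@H](CCc2ccc(OC(C)C)cc2OC)c2ccc(OC)cc2)c(OC)c1
F5 | step 8 | diethyl (3,5-dimethoxy-4-{(1S)-3-[2-methoxy-4-(propan-2-yloxy)phenyl]-1-(4-methoxyphenyl)propyl}benzyl)phosphonate | CCOP(=O)(Cc1cc(OC)c([C@@H](CCc2ccc(OC(C)C)cc2OC)c2ccc(OC)cc2)c(OC)c1)OCC
F6 | step 2 | 1-[2-methoxy-4-(propan-2-yloxy)phenyl]ethanone | CC(=O)c1ccc(OC(C)C)cc1OC
F7 | step 2 | (E)-3-(3,5-dimethylisoxazol-4-yl)-1-[2-methoxy-4-(propan-2-yloxy)phenyl]prop-2-en-1-one | Cc1noc(C)c1/C=C/C(=O)c1ccc(OC(C)C)cc1OC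
F8 | step 2 | (3S)-3-(3,5-dimethylisoxazol-4-yl)-1-[2-methoxy-4-(propan-2-yloxy)phenyl]-3-(4-methoxyphenyl)propan-1-one | Cc1noc(C)c1[C@@H](CC(=O)c1ccc(OC(C)C)cc1OC)c1ccc(OC)cc1
F9 | step 2 | 4-{(1S)-3-[2-methoxy-4-(propan-2-yloxy)phenyl]-1-(4-methoxyphenyl)propyl}-3,5-dimethylisoxazole | Cc1noc(C)c1[C@@H](CCc1ccc(OC(C)C)cc1OC)c1ccc(OC)cc1
F10 | step 2 | (3Z)-4-amino-3-{(1S)-3-[2-methoxy-4-(propan-2-yloxy)phenyl]-1-(4-methoxyphenyl)propyl}pent-3-en-2-one | C/C(N)=C(/C(C)=O)[C@@H](CCc1ccc(OC(C)C)cc1OC)c1ccc(OC)cc1
F11 | step 6 | (E)-3-[4-(propan-2-yloxy)phenyl]prop-2-enal | CC(C)Oc1ccc(/C=C/C=O)cc1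
F12 | step 6 | (7E)-6-hydroxy-3-{(1R)-3-[2-methoxy-4-(propan-2-yloxy)phenyl]-1-(4-methoxyphenyl)propyl}-8-[4-(propan-2-yloxy)phenyl]oct-7-ene-2,4-dione | CC(=O)C(C(=O)CC(O)/C=C/c1ccc(OC(C)C)cc1)[C@@H](CCc1ccc(OC(C)C)cc1OC)c1ccc(OC)cc1
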